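A direct plan would make the trans ester aldehyde A1 from a cyclohexenone by an amide acetal Claisen rearrangement, carbonylation and hydrogenation, and would set the oxygenated quaternary carbon by an aldol addition of the enolate of the lactic acid-derived dioxolanone A2.
It would then deoxygenate the adduct and rebuild it into the tertiary vinyl carbinol A3, join the arene by a B-alkyl Suzuki coupling, close the chroman A4 by a palladium-catalysed aryl ether formation and dehydrogenate A4 to the chromene.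
Its weakest steps would be:
(a) the passage from the aldol adduct to A3 (thioacylation, radical deoxygenation, acetal opening with reduction, oxidation, methylenation), which would add length without adding complexity;
(b) the aryl ether ring closure of a hindered tertiary alcohol onto an aryl bromide with an ortho substituent, where slow C–O reductive elimination would let hydrodebromination compete;
(c) the late dehydrogenation of A4 with a quinone, which would have to stop at the chromene in an electron-rich ring that also carries a benzylic methyl group.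

The new route would close the cyclohexane last, on a finished chromene. It would exploit the carboxyl group on cyclohexane C1: C2 is its β-carbon and C1 its α-carbon, so the C2–C3 and C1–C6 bonds are a conjugate addition and an enolate alkylation. (R)-Linalool would supply chromene C2; aromatic substitution and ring-closing metathesis would give the pyran without redox steps. The key step would add a tertiary radical to an enoyl oxazolidinone, forming the quaternary–tertiary C3–C2 bond and setting C2 under auxiliary control, independently of the remote chromene centre; the same auxiliary would direct the ring closure that sets C1. The aldol/deoxygenation detour, the tertiary C–O coupling and the chroman dehydrogenation would disappear.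

Key step: step 9

Assumption: commercial (R)-(−)-linalool would be used in enantiomerically enriched form; any (S) enantiomer would become a diastereomer once the auxiliary is attached (compound 12 onward) and would be removed there.

Step 1
Reactants: 1 (R)-(−)-linalool [(3R)-3,7-dimethylocta-1,6-dien-3-ol]; 2 2,6-difluoro-4-methylbenzaldehyde
Product: 4 2-{[(3R)-3,7-dimethylocta-1,6-dien-3-yl]oxy}-6-fluoro-4-methylbenzaldehyde, via sodium alkoxide 3 (not isolated)
Conditions: NaH (1.15 equiv), DMF, 0 °C, 30 min; added to 2 (1.5 equiv) in DMF at −20 °C, then to rt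
Reagents that add atoms: none
Why: Nucleophilic aromatic substitution (addition–elimination) of the tertiary alkoxide at a fluoride activated by the ortho formyl group forms the aryl–O bond without touching the C–O bond of linalool, so the (R) carbinol is retained as the future chromene C2, and the new alkoxy group deactivates the second fluoride.

Step 2
Reactants: 4 2-{[(3R)-3,7-dimethylocta-1,6-dien-3-yl]oxy}-6-fluoro-4-methylbenzaldehyde
Product: 7 2-{[tert-butyl(dimethyl)silyl]oxy}-6-{[(3R)-3,7-dimethylocta-1,6-dien-3-yl]oxy}-4-methylbenzaldehyde, via sulfonylethyl ether 5 (not isolated), via phenol 6 (not isolated)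
Conditions: MeSO2CH2CH2OH (1.5 equiv), NaH (3 equiv), DMF, 0 °C to rt; aq NH4Cl work-up; then TBSCl (1.3 equiv), imidazole (2.5 equiv), CH2Cl2, rt
Reagents that add atoms: 2-(methylsulfonyl)ethanol CS(=O)(=O)CCO; tert-butyl(chloro)dimethylsilane CC(C)(C)[Si](C)(C)Cl
Why: A second nucleophilic aromatic substitution ortho to the formyl group followed by E1cB loss of ethenyl methyl sulfone unmasks the phenol without hydroxide (no Cannizzaro reaction), and silylation gives an ether that should survive ylide, ruthenium carbene, tin radical and amide base.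

Step 3
Reactants: 7 2-{[tert-butyl(dimethyl)silyl]oxy}-6-{[(3R)-3,7-dimethylocta-1,6-dien-3-yl]oxy}-4-methylbenzaldehyde
Product: 8 tert-butyl(3-{[(3R)-3,7-dimethylocta-1,6-dien-3-yl]oxy}-2-ethenyl-5-methylphenoxy)dimethylsilane
Conditions: MePPh3Br (1.6 equiv), NaN(SiMe3)2 (1.5 equiv), THF, 0 °C; then 7, 0 °C to rt
Reagents that add atoms: methyltriphenylphosphonium bromide C[P+](c1ccccc1)(c1ccccc1)c1ccccc1.[Br-]
Why: Wittig methylenation of the non-enolisable benzaldehyde installs the styrene carbon that becomes C4 of the chromene.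

Step 4
Reactants: 8 tert-butyl(3-{[(3R)-3,7-dimethylocta-1,6-dien-3-yl]oxy}-2-ethenyl-5-methylphenoxy)dimethylsilane
Product: 9 tert-butyl{[(2R)-2,7-dimethyl-2-(4-methylpent-3-en-1-yl)-2H-chromen-5-yl]oxy}dimethylsilane
Conditions: second-generation Grubbs catalyst (H2IMes)(PCy3)Cl2Ru=CHPh (3 mol%), CH2Cl2 (5 mM), 35 °C, dark
Reagents that add atoms: none
Why: In this ring-closing olefin metathesis the ruthenium carbene should load at the styrene and close the six-membered pyran onto the vinyl group (C3=C4 bond) faster than the trisubstituted olefin can react, and C2 is not involved so its configuration is kept.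

Step 5
Reactants: 10 (4S)-4-(diphenylmethyl)-1,3-oxazolidin-2-one
Product: 11 (4S)-4-(diphenylmethyl)-3-(prop-2-enoyl)-1,3-oxazolidin-2-one
Conditions: acrylic acid (1.3 equiv), t-BuCOCl (1.25 equiv), Et3N (2.6 equiv), THF, −20 °C, 1 h; then LiCl (1.1 equiv) and 10, −20 °C to rt
Reagents that add atoms: acrylic acid C=CC(=O)O
Why: N-Acylation of the oxazolidinone by the mixed pivalic anhydride of acrylic acid, promoted by LiCl, avoids the polymerisation that acryloyl chloride with a lithiated oxazolidinone tends to give.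

Step 6
Reactants: 9 tert-butyl{[(2R)-2,7-dimethyl-2-(4-methylpent-3-en-1-yl)-2H-chromen-5-yl]oxy}dimethylsilane; 11 (4S)-4-(diphenylmethyl)-3-(prop-2-enoyl)-1,3-oxazolidin-2-one
Product: 12 (4S)-3-{(2E)-5-[(2R)-5-{[tert-butyl(dimethyl)silyl]oxy}-2,7-dimethyl-2H-chromen-2-yl]pent-2-enoyl}-4-(diphenylmethyl)-1,3-oxazolidin-2-one
Conditions: 11 (3 equiv), second-generation Hoveyda–Grubbs catalyst (H2IMes)Cl2Ru=CH(C6H4-2-OiPr) (5 mol%), CH2Cl2, 40 °C, argon sweep, dark
Reagents that add atoms: none
Why: Olefin cross metathesis between the prenyl-type trisubstituted olefin and the electron-poor acryloyl imide releases 2-methylpropene and should give the E-enoyl imide, while the unstrained endocyclic chromene olefin is not opened.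

Step 7
Reactants: 13 5-chloropentan-2-one
Product: 14 5-chloro-2-methylpentan-2-ol
Conditions: MeMgBr (3 M in Et2O, 1.1 equiv), Et2O, −30 to 0 °C; cold aq NH4Cl
Reagents that add atoms: methylmagnesium bromide C[Mg]Br
Why: Grignard addition to the ketone at low temperature with a cold quench gives the tertiary alcohol before the chloro alkoxide can close to a tetrahydrofuran.

Step 8
Reactants: 14 5-chloro-2-methylpentan-2-ol
Product: 15 5-chloro-2-iodo-2-methylpentane
Conditions: 57% aq HI (3 equiv), 0 °C, 30 min, dark; pentane extraction, used at once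
Reagents that add atoms: hydrogen iodide I
Why: SN1 substitution through the tertiary cation exchanges only the tertiary hydroxyl, the primary chloride being inert to iodide at 0 °C.

Step 9 (key step)
Reactants: 12 (4S)-3-{(2E)-5-[(2R)-5-{[tert-butyl(dimethyl)silyl]oxy}-2,7-dimethyl-2H-chromen-2-yl]pent-2-enoyl}-4-(diphenylmethyl)-1,3-oxazolidin-2-one; 15 5-chloro-2-iodo-2-methylpentane
Product: 16 (4S)-3-[(3R)-3-{2-[(2R)-5-{[tert-butyl(dimethyl)silyl]oxy}-2,7-dimethyl-2H-chromen-2-yl]ethyl}-7-chloro-4,4-dimethylheptanoyl]-4-(diphenylmethyl)-1,3-oxazolidin-2-one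
Conditions: 15 (5 equiv), Yb(OTf)3 (1.0 equiv), Bu3SnH (2.5 equiv), Et3B (1 M in hexane, 0.3 equiv in portions), air by syringe, CH2Cl2/THF 4:1, −78 °C, dark
Reagents that add atoms: none
Why: Ethyl radicals from Et3B and oxygen abstract iodine from 15; the nucleophilic tertiary radical adds to the β-carbon of the enoyl imide, whose two carbonyl groups are held syn and s-cis by chelation to Yb(OTf)3, and the α-acyl radical takes hydrogen from Bu3SnH, which carries the chain. The closest known reaction type is the Lewis acid-mediated diastereoselective Giese addition of tert-butyl and isopropyl radicals to N-crotonoyl and N-cinnamoyl 4-(diphenylmethyl)oxazolidin-2-ones. No ring is closed here, but the step makes the most hindered C–C bond of the target, between the quaternary C3 and the tertiary C2 of the future cyclohexane, and brings in all remaining ring carbons with a leaving group at C6 for the 6-exo-tet closure of step 11. The new stereocentre (cyclohexane C2, 3R in 16) is controlled by the auxiliary alone: in the chelate the CHPh2 group of the (4S) auxiliary covers one face of the β-carbon and the radical enters from the other, whatever the configuration of the remote chromene C2. The step needs chemoselectivity for the enoyl imide over the chromene C3=C4 bond and the C–Cl bond, which Lewis acid activation of the acceptor, the low affinity of a nucleophilic radical for an electron-rich cis-disubstituted styrene and the slow chlorine abstraction by tin radicals should secure. The low temperature should also let hydrogen transfer from Bu3SnH outrun cyclisation of the adduct radical onto the chromene.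

Step 10
Reactants: 16 (4S)-3-[(3R)-3-{2-[(2R)-5-{[tert-butyl(dimethyl)silyl]oxy}-2,7-dimethyl-2H-chromen-2-yl]ethyl}-7-chloro-4,4-dimethylheptanoyl]-4-(diphenylmethyl)-1,3-oxazolidin-2-one
Product: 17 (4S)-3-[(3R)-3-{2-[(2R)-5-{[tert-butyl(dimethyl)silyl]oxy}-2,7-dimethyl-2H-chromen-2-yl]ethyl}-7-iodo-4,4-dimethylheptanoyl]-4-(diphenylmethyl)-1,3-oxazolidin-2-one
Conditions: NaI (5 equiv), acetone, 56 °C, dark
Reagents that add atoms: sodium iodide [Na+].[I-]
Why: Finkelstein halide exchange under neutral conditions gives a primary iodide reactive enough to be alkylated by a thermally fragile imide enolate at low temperature.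

Step 11
Reactants: 17 (4S)-3-[(3R)-3-{2-[(2R)-5-{[tert-butyl(dimethyl)silyl]oxy}-2,7-dimethyl-2H-chromen-2-yl]ethyl}-7-iodo-4,4-dimethylheptanoyl]-4-(diphenylmethyl)-1,3-oxazolidin-2-one
Product: 19 (4S)-3-{[(1S,2R)-2-{2-[(2R)-5-{[tert-butyl(dimethyl)silyl]oxy}-2,7-dimethyl-2H-chromen-2-yl]ethyl}-3,3-dimethylcyclohexyl]carbonyl}-4-(diphenylmethyl)-1,3-oxazolidin-2-one, via sodium Z-enolate 18 (not isolated)
Conditions: NaN(SiMe3)2 (1.1 equiv), THF, −78 °C, 30 min; then −78 to −20 °C; aq NH4Cl
Reagents that add atoms: none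
Why: Intramolecular alkylation of the chelated Z-enolate (6-exo-tet) closes the cyclohexane on the enolate face anti to the CHPh2 group, which is also the face that holds the tether when the C2–H bond eclipses the enolate to avoid allylic strain, so auxiliary and substrate should both lead to the trans (1S,2R) ring.

Step 12
Reactants: 19 (4S)-3-{[(1S,2R)-2-{2-[(2R)-5-{[tert-butyl(dimethyl)silyl]oxy}-2,7-dimethyl-2H-chromen-2-yl]ethyl}-3,3-dimethylcyclohexyl]carbonyl}-4-(diphenylmethyl)-1,3-oxazolidin-2-one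
Product: 21 (1S,2R)-2-{2-[(2R)-5-hydroxy-2,7-dimethyl-2H-chromen-2-yl]ethyl}-3,3-dimethylcyclohexane-1-carboxylic acid (CNP0144010.1), via silyl ether acid 20 (not isolated)
Conditions: LiOH·H2O (4 equiv), 30% H2O2 (8 equiv), THF/H2O 3:1, 0 °C, dark; aq Na2SO3, 0 °C; then LiOH·H2O (6 equiv), MeOH, rt; 1 M HCl to pH 4 at 0 °C
Reagents that add atoms: hydrogen peroxide OO
Why: Hydroperoxide anion cleaves the hindered imide at the exocyclic carbonyl without epimerising C1, sulfite reduces the peracid before acidification so that the chromene is not epoxidised, and hydroxide then removes the aryl silyl ether.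

## Compound list
1 | (R)-(−)-linalool, (3R)-3,7-dimethylocta-1,6-dien-3-ol | C=C[C@](C)(O)CCC=C(C)C | starting material
2 | 2,6-difluoro-4-methylbenzaldehyde | Cc1cc(F)c(C=O)c(F)c1 | starting material
3 | sodium (3R)-3,7-dimethylocta-1,6-dien-3-olate | C=C[C@](C)([O-])CCC=C(C)C.[Na+] | intermediate
4 | 2-{[(3R)-3,7-dimethylocta-1,6-dien-3-yl]oxy}-6-fluoro-4-methylbenzaldehyde | C=C[C@](C)(Oc1cc(C)cc(F)c1C=O)CCC=C(C)C | intermediate
5 | 2-{[(3R)-3,7-dimethylocta-1,6-dien-3-yl]oxy}-4-methyl-6-[2-(methylsulfonyl)ethoxy]benzaldehyde | C=C[C@](C)(Oc1cc(C)cc(OCCS(C)(=O)=O)c1C=O)CCC=C(C)C | intermediate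
6 | 2-{[(3R)-3,7-dimethylocta-1,6-dien-3-yl]oxy}-6-hydroxy-4-methylbenzaldehyde | C=C[C@](C)(Oc1cc(C)cc(O)c1C=O)CCC=C(C)C | intermediate
7 | 2-{[tert-butyl(dimethyl)silyl]oxy}-6-{[(3R)-3,7-dimethylocta-1,6-dien-3-yl]oxy}-4-methylbenzaldehyde | C=C[C@](C)(Oc1cc(C)cc(O[Si](C)(C)C(C)(C)C)c1C=O)CCC=C(C)C | intermediate
8 | tert-butyl(3-{[(3R)-3,7-dimethylocta-1,6-dien-3-yl]oxy}-2-ethenyl-5-methylphenoxy)dimethylsilane | C=C[C@](C)(Oc1cc(C)cc(O[Si](C)(C)C(C)(C)C)c1C=C)CCC=C(C)C | intermediate
9 | tert-butyl{[(2R)-2,7-dimethyl-2-(4-methylpent-3-en-1-yl)-2H-chromen-5-yl]oxy}dimethylsilane | Cc1cc(O[Si](C)(C)C(C)(C)C)c2c(c1)O[C@](C)(CCC=C(C)C)C=C2 | intermediate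
10 | (4S)-4-(diphenylmethyl)-1,3-oxazolidin-2-one | O=C1N[C@@H](C(c2ccccc2)c2ccccc2)CO1 | starting material
11 | (4S)-4-(diphenylmethyl)-3-(prop-2-enoyl)-1,3-oxazolidin-2-one | C=CC(=O)N1[C@@H](C(c2ccccc2)c2ccccc2)COC1=O | intermediate
12 | (4S)-3-{(2E)-5-[(2R)-5-{[tert-butyl(dimethyl)silyl]oxy}-2,7-dimethyl-2H-chromen-2-yl]pent-2-enoyl}-4-(diphenylmethyl)-1,3-oxazolidin-2-one | Cc1cc(O[Si](C)(C)C(C)(C)C)c2c(c1)O[C@](C)(CC/C=C/C(=O)N1[C@@H](C(c3ccccc3)c3ccccc3)COC1=O)C=C2 | intermediate
13 | 5-chloropentan-2-one | CC(=O)CCCCl | starting material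
14 | 5-chloro-2-methylpentan-2-ol | CC(C)(O)CCCCl | intermediate
15 | 5-chloro-2-iodo-2-methylpentane | CC(C)(I)CCCCl | intermediate
16 | (4S)-3-[(3R)-3-{2-[(2R)-5-{[tert-butyl(dimethyl)silyl]oxy}-2,7-dimethyl-2H-chromen-2-yl]ethyl}-7-chloro-4,4-dimethylheptanoyl]-4-(diphenylmethyl)-1,3-oxazolidin-2-one | Cc1cc(O[Si](C)(C)C(C)(C)C)c2c(c1)O[C@](C)(CC[C@H](CC(=O)N1[C@@H](C(c3ccccc3)c3ccccc3)COC1=O)C(C)(C)CCCCl)C=C2 | intermediate
17 | (4S)-3-[(3R)-3-{2-[(2R)-5-{[tert-butyl(dimethyl)silyl]oxy}-2,7-dimethyl-2H-chromen-2-yl]ethyl}-7-iodo-4,4-dimethylheptanoyl]-4-(diphenylmethyl)-1,3-oxazolidin-2-one | Cc1cc(O[Si](C)(C)C(C)(C)C)c2c(c1)O[C@](C)(CC[C@H](CC(=O)N1[C@@H](C(c3ccccc3)c3ccccc3)COC1=O)C(C)(C)CCCI)C=C2 | intermediate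
18 | sodium Z-enolate of 17 | Cc1cc(O[Si](C)(C)C(C)(C)C)c2c(c1)O[C@](C)(CC[C@H](/C=C(\[O-])N1[C@@H](C(c3ccccc3)c3ccccc3)COC1=O)C(C)(C)CCCI)C=C2.[Na+] | intermediate
19 | (4S)-3-{[(1S,2R)-2-{2-[(2R)-5-{[tert-butyl(dimethyl)silyl]oxy}-2,7-dimethyl-2H-chromen-2-yl]ethyl}-3,3-dimethylcyclohexyl]carbonyl}-4-(diphenylmethyl)-1,3-oxazolidin-2-one | Cc1cc(O[Si](C)(C)C(C)(C)C)c2c(c1)O[C@](C)(CC[C@@H]1[C@@H](C(=O)N3[C@@H](C(c4ccccc4)c4ccccc4)COC3=O)CCCC1(C)C)C=C2 | intermediate
20 | (1S,2R)-2-{2-[(2R)-5-{[tert-butyl(dimethyl)silyl]oxy}-2,7-dimethyl-2H-chromen-2-yl]ethyl}-3,3-dimethylcyclohexane-1-carboxylic acid | Cc1cc(O[Si](C)(C)C(C)(C)C)c2c(c1)O[C@](C)(CC[C@@H]1[C@@H](C(=O)O)CCCC1(C)C)C=C2 | intermediate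
21 | (1S,2R)-2-{2-[(2R)-5-hydroxy-2,7-dimethyl-2H-chromen-2-yl]ethyl}-3,3-dimethylcyclohexane-1-carboxylic acid (CNP0144010.1) | Cc1cc(O)c2c(c1)O[C@](C)(CC[C@@H]1[C@@H](C(=O)O)CCCC1(C)C)C=C2 | target

Total step count: 12. Longest linear sequence: 9 steps (steps 1, 2, 3, 4, 6, 9, 10, 11 and 12, from compound 1).

Steps most likely to fail:

Step 9 (key step). The tertiary radical might be reduced by Bu3SnH before it adds to the β-substituted acceptor, the adduct radical might cyclise onto the chromene double bond, or facial control might be incomplete. The fallback would replace the radical by a copper-mediated two-electron conjugate addition and would set out from compound 12. Commercial 2-methylpent-4-en-2-ol F1 would be converted with concentrated HCl into 4-chloro-4-methylpent-1-ene F2 and with Mg into (2-methylpent-4-en-2-yl)magnesium chloride F3. Addition of F3 with CuBr·SMe2 (THF/Me2S, −78 to −20 °C) to the magnesium-chelated imide 12 would give, with the same facial sense, the hept-6-enoyl imide F4. Hydroboration of the terminal olefin with 9-BBN (B-alkyl borane F5) and oxidation with Me3NO would give the primary alcohol F6, and I2/PPh3/imidazole would come back to the route at compound 17.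

Step 6. Turnover might stall because the trisubstituted olefin enters the catalytic cycle slowly and the acryloyl imide can chelate the ruthenium carbene or dimerise. The fallback would set out from compound 8 and replace metathesis at the prenyl group by oxidative cleavage and olefination. mCPBA (CH2Cl2, NaHCO3, 0 °C) would epoxidise only the trisubstituted olefin to give epoxide F7 (both epimers), and H5IO6 (THF/Et2O, 0 °C) would cleave it to aldehyde F8. Ring-closing metathesis as in step 4 would give chromene aldehyde F9. A Horner–Wadsworth–Emmons reaction (LiCl, i-Pr2NEt, MeCN) with phosphonate F11, made from 10 by N-bromoacetylation (bromoacetyl imide F10) and Arbuzov reaction with P(OEt)3, would come back to the route at compound 12.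

Step 1. The hindered alkoxide might attack the formyl group (hemiacetal formation followed by hydride transfer) instead of the ring carbon, or displace both fluorides. The fallback would set out from compound 1 and carry the formyl group as a nitrile. Substitution on 2,6-difluoro-4-methylbenzonitrile F12 would give fluoro nitrile F13, and the sequence of step 2 would give silyloxy nitrile F16 by way of sulfonylethyl ether F14 and phenol F15. Reduction with i-Bu2AlH (toluene, −78 °C; hydrolysis of the imine on work-up) would come back to the route at compound 7.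

Further compounds
F1 | step 9 | 2-methylpent-4-en-2-ol | C=CCC(C)(C)O
F2 | step 9 | 4-chloro-4-methylpent-1-ene | C=CCC(C)(C)Cl
F3 | step 9 | (2-methylpent-4-en-2-yl)magnesium chloride | C=CCC(C)(C)[Mg]Cl
F4 | step 9 | (4S)-3-[(3R)-3-{2-[(2R)-5-{[tert-butyl(dimethyl)silyl]oxy}-2,7-dimethyl-2H-chromen-2-yl]ethyl}-4,4-dimethylhept-6-enoyl]-4-(diphenylmethyl)-1,3-oxazolidin-2-one | Cc1cc(O[Si](C)(C)C(C)(C)C)c2c(c1)O[C@](C)(CC[C@H](CC(=O)N1[C@@H](C(c3ccccc3)c3ccccc3)COC1=O)C(C)(C)CC=C)C=C2
F5 | step 9 | (4S)-3-[(3R)-7-(9-borabicyclo[3.3.1]nonan-9-yl)-3-{2-[(2R)-5-{[tert-butyl(dimethyl)silyl]oxy}-2,7-dimethyl-2H-chromen-2-yl]ethyl}-4,4-dimethylheptanoyl]-4-(diphenylmethyl)-1,3-oxazolidin-2-one | Cc1cc(O[Si](C)(C)C(C)(C)C)c2c(c1)O[C@](C)(CC[C@H](CC(=O)N1[C@@H](C(c3ccccc3)c3ccccc3)COC1=O)C(C)(C)CCCB1C3CCCC1CCC3)C=C2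
F6 | step 9 | (4S)-3-[(3R)-3-{2-[(2R)-5-{[tert-butyl(dimethyl)silyl]oxy}-2,7-dimethyl-2H-chromen-2-yl]ethyl}-7-hydroxy-4,4-dimethylheptanoyl]-4-(diphenylmethyl)-1,3-oxazolidin-2-one | Cc1cc(O[Si](C)(C)C(C)(C)C)c2c(c1)O[C@](C)(CC[C@H](CC(=O)N1[C@@H](C(c3ccccc3)c3ccccc3)COC1=O)C(C)(C)CCCO)C=C2
F7 | step 6 | tert-butyl[3-({(3R)-5-(3,3-dimethyloxiran-2-yl)-3-methylpent-1-en-3-yl}oxy)-2-ethenyl-5-methylphenoxy]dimethylsilane (both epoxide epimers) | C=C[C@](C)(Oc1cc(C)cc(O[Si](C)(C)C(C)(C)C)c1C=C)CCC1OC1(C)C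
F8 | step 6 | (4R)-4-(3-{[tert-butyl(dimethyl)silyl]oxy}-2-ethenyl-5-methylphenoxy)-4-methylhex-5-enal | C=C[C@](C)(Oc1cc(C)cc(O[Si](C)(C)C(C)(C)C)c1C=C)CCC=O
F9 | step 6 | 3-[(2R)-5-{[tert-butyl(dimethyl)silyl]oxy}-2,7-dimethyl-2H-chromen-2-yl]propanal | Cc1cc(O[Si](C)(C)C(C)(C)C)c2c(c1)O[C@](C)(CCC=O)C=C2
F10 | step 6 | (4S)-3-(bromoacetyl)-4-(diphenylmethyl)-1,3-oxazolidin-2-one | O=C(CBr)N1[C@@H](C(c2ccccc2)c2ccccc2)COC1=O
F11 | step 6 | diethyl {2-[(4S)-4-(diphenylmethyl)-2-oxo-1,3-oxazolidin-3-yl]-2-oxoethyl}phosphonate | CCOP(=O)(CC(=O)N1[C@@H](C(c2ccccc2)c2ccccc2)COC1=O)OCC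
F12 | step 1 | 2,6-difluoro-4-methylbenzonitrile | Cc1cc(F)c(C#N)c(F)c1
F13 | step 1 | 2-{[(3R)-3,7-dimethylocta-1,6-dien-3-yl]oxy}-6-fluoro-4-methylbenzonitrile | C=C[C@](C)(Oc1cc(C)cc(F)c1C#N)CCC=C(C)C
F14 | step 1 | 2-{[(3R)-3,7-dimethylocta-1,6-dien-3-yl]oxy}-4-methyl-6-[2-(methylsulfonyl)ethoxy]benzonitrile | C=C[C@](C)(Oc1cc(C)cc(OCCS(C)(=O)=O)c1C#N)CCC=C(C)C
F15 | step 1 | 2-{[(3R)-3,7-dimethylocta-1,6-dien-3-yl]oxy}-6-hydroxy-4-methylbenzonitrile | C=C[C@](C)(Oc1cc(C)cc(O)c1C#N)CCC=C(C)C
F16 | step 1 | 2-{[tert-butyl(dimethyl)silyl]oxy}-6-{[(3R)-3,7-dimethylocta-1,6-dien-3-yl]oxy}-4-methylbenzonitrile | C=C[C@](C)(Oc1cc(C)cc(O[Si](C)(C)C(C)(C)C)c1C#N)CCC=C(C)C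
A1 | direct plan | methyl (1S,2R)-3,3-dimethyl-2-(2-oxoethyl)cyclohexane-1-carboxylate | O=CC[C@@H]1[C@@H](C(=O)OC)CCCC1(C)C
A2 | direct plan | (2S,5S)-2-tert-butyl-5-methyl-1,3-dioxolan-4-one | C[C@@H]1O[C@H](C(C)(C)C)OC1=O
A3 | direct plan | methyl (1S,2R)-2-[(3R)-3-hydroxy-3-methylpent-4-en-1-yl]-3,3-dimethylcyclohexane-1-carboxylate | O[C@](C)(CC[C@@H]1[C@@H](C(=O)OC)CCCC1(C)C)C=C
A4 | direct plan | methyl (1S,2R)-2-{2-[(2R)-5-(methoxymethoxy)-2,7-dimethyl-3,4-dihydro-2H-chromen-2-yl]ethyl}-3,3-dimethylcyclohexane-1-carboxylate | Cc1cc(OCOC)c2c(c1)O[C@](C)(CC[C@@H]1[C@@H](C(=O)OC)CCCC1(C)C)CC2
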